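**Retrosynthetic overview**

1. Numbering: ring B plus the ether bridge is a 9-oxabicyclo[3.3.1]nonane: C1 (O-bearing ring A/B fusion), C2 (alkene ring A/B fusion), C3 (ketone), C4 (methyl-bearing ring B/C fusion), C5 (O-bearing ring B/C fusion), C6 (CH2), C7 (CHOH), C8 (CHMe), O9 (bridge). Ring A is C1, C2 plus the methoxymethyl-cyclopentene carbons; ring C is C4, C5 plus the isopropyl-cyclopentenone carbons.
2. Enabling feature: C1 is an ether carbon lying β to the C3 ketone through C2, and O9 on C5 reaches it over the path C5–C6–C7–C8–C1. C1 is therefore a masked ketone whose oxocarbenium ion can be closed first by O9 (ring O9–C5–C6–C7–C8–C1) and then by the C2 enol of a C4 acetyl group (ring O9–C1–C2–C3–C4–C5); these two six-membered closures together make ring B.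
3. Disconnections: ring A last, by aldol condensation of C2 onto a methoxymethyl ketone; O9–C1 and C1–C2 in one Lewis-acid cascade from a monocyclic ring-C cyclopentenone carrying a C1 ethylene ketal; ring C by C4–C5 aldol closure of a Z-enedione released from a 2,3,5-trisubstituted furan with singlet oxygen.
4. Stereochemistry: C7 and C8 come from a catalytic anti-crotylation; C5 (and with it C4) from chelation-controlled 1,3-anti addition to the C5 ketone beside the C7 p-methoxybenzyl (PMB) ether; C1 is fixed by the bridge.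
5. Ring order: C (step 12), then B with the O9 bridge (step 13), then A (step 15); the chain is assembled on 3-bromofuran.

Key step: step 13

Assumptions: (R)-SEGPHOS is taken as the ligand antipode that gives the (2S,3R) alcohol in step 2 (its enantiomer is used if the sense is opposite); the two side-chain centres created in step 9 are not controlled and are left undefined because steps 10 to 12 erase them.

**Route**

Step 1
Reactants: 1 3-bromofuran; 2 oxirane
Product: 4 2-(3-bromofuran-2-yl)ethan-1-ol, via 3-bromo-2-lithiofuran 3 (not isolated)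
Conditions: LiN(iPr)2, THF, −78 °C; then 2, BF3·OEt2, −78 °C; aq. NH4Cl
Reagents that add atoms: oxirane (2), C1CO1
Why: Directed ortho-lithiation removes the C2 proton next to bromine, and the 2-furyllithium should open the BF3-activated epoxide at −78 °C, below the temperature at which the bromolithiofuran rearranges.

Step 2
Reactants: 4 2-(3-bromofuran-2-yl)ethan-1-ol; 5 but-3-en-2-yl acetate (racemic)
Product: 7 (2S,3R)-1-(3-bromofuran-2-yl)-3-methylpent-4-en-2-ol, via furylacetaldehyde 6 (not isolated)
Conditions: [Ir(cod)Cl]2 (2.5 mol%), (R)-SEGPHOS (5 mol%), 4-cyano-3-nitrobenzoic acid (10 mol%), Cs2CO3 (20 mol%), THF, 90 °C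
Reagents that add atoms: but-3-en-2-yl acetate (5), CC(OC(C)=O)C=C
Why: Iridium-catalysed transfer-hydrogenative carbonyl crotylation from the alcohol oxidation level: the sensitive aldehyde 6 is formed only transiently, the (E)-σ-crotyl iridium species adds through a closed chair transition state to give the anti C7/C8 relationship, and the ligand sets the absolute sense.

Step 3
Reactants: 7 (2S,3R)-1-(3-bromofuran-2-yl)-3-methylpent-4-en-2-ol
Product: 8 3-bromo-2-[(2S,3R)-2-(4-methoxybenzyloxy)-3-methylpent-4-en-1-yl]furan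
Conditions: NaH, 4-methoxybenzyl chloride, Bu4NI (cat.), DMF, 0 °C → rt
Reagents that add atoms: 4-methoxybenzyl chloride, COc1ccc(CCl)cc1
Why: Williamson etherification; the PMB ether is chosen because it can chelate in step 12 and can be removed oxidatively at the end.

Step 4
Reactants: 8 3-bromo-2-[(2S,3R)-2-(4-methoxybenzyloxy)-3-methylpent-4-en-1-yl]furan
Product: 9 (3S,4S)-5-(3-bromofuran-2-yl)-4-(4-methoxybenzyloxy)-3-methylpentan-2-one
Conditions: PdCl2 (10 mol%), CuCl (1 equiv), O2 (1 atm), DMF/H2O (7:1), rt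
Reagents that add atoms: water, O; dioxygen (terminal oxidant), O=O
Why: Tsuji–Wacker oxidation: Markovnikov hydroxypalladation of the terminal alkene should give the methyl ketone (the future C1 carbonyl) in a non-basic medium that leaves C8 untouched; the bromine keeps the furan electron-poor towards palladation.

Step 5
Reactants: 10 3-bromo-2-(bromomethyl)prop-1-ene
Product: 11 2-(bromomethyl)-3-methoxyprop-1-ene
Conditions: NaOMe (1.0 equiv), MeOH, 0 °C → rt; distillation
Reagents that add atoms: sodium methoxide, [Na+].[O-]C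
Why: Williamson (SN2) mono-substitution of the symmetrical bis-allylic dibromide with one equivalent of methoxide; the bis-ether is removed by distillation.

Step 6
Reactants: 9 (3S,4S)-5-(3-bromofuran-2-yl)-4-(4-methoxybenzyloxy)-3-methylpentan-2-one; 11 2-(bromomethyl)-3-methoxyprop-1-ene
Product: 13 (6S,7S)-8-(3-bromofuran-2-yl)-1-methoxy-7-(4-methoxybenzyloxy)-6-methyl-2-methylideneoctan-5-one, via lithium enolate 12 (not isolated)
Conditions: LiN(iPr)2, THF, −78 °C; then 11, DMPU, −78 → −30 °C
Reagents that add atoms: 2-(bromomethyl)-3-methoxyprop-1-ene (11), COCC(=C)CBr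
Why: Kinetic enolate alkylation: the hindered amide deprotonates the methyl group and not the C8 methine, so C8 and the β-ether are preserved, and the allylic bromide reacts by SN2.

Step 7
Reactants: 13 (6S,7S)-8-(3-bromofuran-2-yl)-1-methoxy-7-(4-methoxybenzyloxy)-6-methyl-2-methylideneoctan-5-one
Product: 14 2-[(2S,3S)-4-(3-bromofuran-2-yl)-3-(4-methoxybenzyloxy)butan-2-yl]-2-[3-(methoxymethyl)but-3-en-1-yl]-1,3-dioxolane
Conditions: Me3SiOCH2CH2OSiMe3, Me3SiOTf (5 mol%), CH2Cl2, −78 → −20 °C; pyridine quench
Reagents that add atoms: 1,2-bis(trimethylsilyloxy)ethane, C[Si](C)(C)OCCO[Si](C)(C)C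
Why: Silyl-triflate-catalysed aprotic ketalisation at low temperature should form the dioxolane without enolising the ketone towards C8; the ketal protects C1 from organolithium reagents and is the oxocarbenium precursor for step 13.

Step 8
Reactants: 14 bromofuran ketal; 15 isopropylzinc bromide
Product: 16 2-[(2S,3S)-3-(4-methoxybenzyloxy)-4-[3-(propan-2-yl)furan-2-yl]butan-2-yl]-2-[3-(methoxymethyl)but-3-en-1-yl]-1,3-dioxolane
Conditions: Pd(OAc)2 (2 mol%), CPhos (4 mol%), THF/toluene, rt
Reagents that add atoms: isopropylzinc bromide (15), CC(C)[Zn]Br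
Why: Negishi cross-coupling of a secondary alkylzinc with a heteroaryl bromide; the biaryl phosphine favours reductive elimination over β-hydride elimination, so the isopropyl group should not isomerise to n-propyl.

Step 9
Reactants: 16 isopropylfuran ketal; 17 cis-2,3-dimethyloxirane
Product: 19 3-[5-{(2S,3S)-2-(4-methoxybenzyloxy)-3-[2-(3-(methoxymethyl)but-3-en-1-yl)-1,3-dioxolan-2-yl]butyl}-4-(propan-2-yl)furan-2-yl]butan-2-ol, via 5-lithiofuran 18 (not isolated)
Conditions: n-BuLi, THF, −78 → −20 °C; then 17, BF3·OEt2, −78 °C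
Reagents that add atoms: cis-2,3-dimethyloxirane (17), C[C@H]1O[C@H]1C
Why: α-Lithiation of the furan at its only free position next to oxygen, then BF3-assisted SN2 opening of the meso epoxide; the two new centres are not controlled and are erased in steps 10 to 12.

Step 10
Reactants: 19 furyl butanol
Product: 20 3-[5-{(2S,3S)-2-(4-methoxybenzyloxy)-3-[2-(3-(methoxymethyl)but-3-en-1-yl)-1,3-dioxolan-2-yl]butyl}-4-(propan-2-yl)furan-2-yl]butan-2-one
Conditions: Dess–Martin periodinane, NaHCO3, CH2Cl2, 0 °C → rt
Reagents that add atoms: none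
Why: Dess–Martin oxidation of the secondary alcohol under buffered, near-neutral conditions that the furan, the ketal and the PMB ether tolerate.

Step 11
Reactants: 20 furyl butanone
Product: 22 Z-enedione CH3CO–CH(CH3)–CO–CH=C(iPr)–CO–CH2–CH(OPMB)–CH(CH3)–C(ketal)–chain, via furan endoperoxide 21 (not isolated)
Conditions: O2, hν (visible), methylene blue (cat.), CH2Cl2, −78 °C; then Me2S, −78 → 0 °C
Reagents that add atoms: dioxygen, O=O
Why: Singlet oxygen adds (4+2) across the trialkylfuran far faster than it attacks the 1,1-disubstituted alkene by an ene reaction, and reduction of the endoperoxide with the sulfide gives the cis-enedione with the future C5 ketone and the C4-H 1,3-diketone in place.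

Step 12
Reactants: 22 Z-enedione
Product: 24 (4R,5S)-5-acetyl-5-methyl-3-(propan-2-yl)-4-(trimethylsilyloxy)-4-{(2S,3S)-2-(4-methoxybenzyloxy)-3-[2-(3-(methoxymethyl)but-3-en-1-yl)-1,3-dioxolan-2-yl]butyl}cyclopent-2-en-1-one, via magnesium aldolate 23 (not isolated)
Conditions: MgBr2·OEt2 (1.5 equiv), Et3N (2 equiv), CH2Cl2, −40 °C; then Me3SiOTf (1.3 equiv), −78 °C; aq. NaHCO3
Reagents that add atoms: trimethylsilyl trifluoromethanesulfonate, C[Si](C)(C)OS(=O)(=O)C(F)(F)F
Why: Soft enolisation gives a magnesium diketonate that closes ring C by a 5-(enolexo)-exo-trig aldol addition onto the cis-disposed C5 ketone; magnesium bridging the acetyl oxygen, the C5 carbonyl oxygen and the C7 ether oxygen should place O and acetyl cis and deliver C4 1,3-anti to the C7 ether (chelation control), and in-flask silylation stops the retro-aldol.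

Step 13
Reactants: 24 ring-C silyl ether
Product: 27 tricyclic bridged ether (ring C fused to the 9-oxabicyclo[3.3.1]nonan-3-one; C1 3-(methoxymethyl)but-3-enyl; C7 OPMB; overview numbering 1S 4S 5R 7S 8S), via silyl enol ether 25 (not isolated), via cyclic mixed ketal 26 (not isolated)
Conditions: LiN(iPr)2, Me3SiCl, THF, −78 °C; evaporate, pentane, filter; then Me3SiOTf (0.3 equiv), CH2Cl2, −78 → −40 °C; aq. NaHCO3
Reagents that add atoms: none
Why: The acetyl group is the only enolisable ketone and is converted to its enol silane; the silyl triflate then opens the C1 dioxolane to an oxocarbenium ion that the C5 silyl ether oxygen captures (6-exo-trig closure of ring O9–C5–C6–C7–C8–C1, forming O9–C1), a second ionisation expels the silylated glycol arm, and the ring oxocarbenium ion at C1 is attacked by the C2 enol silane (6-(enolendo)-endo-trig closure of ring O9–C1–C2–C3–C4–C5), which completes the eight-membered ring B as its two bridged halves. The closest known reaction type is the silyl-triflate-catalysed acetal–enol silane (Mukaiyama) addition in its annulative form, in which 1,5-dicarbonyl compounds and bis(enol silanes) give 9-oxabicyclo[3.3.1]nonan-3-ones. C1 is the only new stereocentre and is fixed by the bridge, because the C2 nucleophile is tied through C3–C4 to C5 and can reach C1 only on the face syn to the C5–C4 bond. The step needs O-attack at C1 ahead of proton loss and no loss of the C8 configuration; the 1,5 relation of the C5 oxygen to C1, base-free catalytic acid at −78 °C and the pre-formed enol silane should secure this, and the reverse order (C2–C1 first, then transannular ether closure) would converge on the same product. The C7 ether ends endo, so the tetrahydropyran ring must close through a boat-like arrangement, as it sits in the natural product.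

Step 14
Reactants: 27 tricyclic bridged ether
Product: 29 tricyclic methoxymethyl ketone (C1 chain CH2CH2COCH2OCH3; otherwise as 27), via vicinal diol 28 (not isolated)
Conditions: OsO4 (2 mol%), NaIO4 (4 equiv), 2,6-lutidine, dioxane/H2O (3:1), rt
Reagents that add atoms: sodium periodate, [Na+].[O-]I(=O)(=O)=O
Why: Lemieux–Johnson cleavage: the electron-rich 1,1-disubstituted alkene should be dihydroxylated in preference to the hindered, electron-poor ring-C enone, and periodate cleaves the diol to the ketone.

Step 15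
Reactants: 29 tricyclic methoxymethyl ketone
Product: 31 7-O-(4-methoxybenzyl)alterbrassicicene C, via ring-A aldol 30 (not isolated)
Conditions: DBU, toluene, 60 °C
Reagents that add atoms: none
Why: Intramolecular aldol condensation of the 1,6-diketone: the C2 enolate (C3 has no other α-hydrogen) adds to the methoxymethyl ketone in a 5-(enolexo)-exo-trig closure of ring A, and E1cB dehydration gives the tetrasubstituted enone; a non-nucleophilic base avoids retro-Claisen cleavage of the 1,3-diketone.

Step 16
Reactants: 31 7-O-(4-methoxybenzyl)alterbrassicicene C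
Product: 32 alterbrassicicene C
Conditions: DDQ, CH2Cl2/pH 7 buffer (10:1), 0 °C → rt
Reagents that add atoms: none
Why: Oxidative PMB cleavage (benzylic hydride abstraction, then hydrolysis) under neutral conditions should free the C7 hydroxyl without touching the enones, the methyl ether or the bridge.

**Compound list**

1 | 3-bromofuran | Brc1ccoc1 | starting material
2 | oxirane | C1CO1 | starting material
3 | 3-bromo-2-lithiofuran | [Li]c1occc1Br | intermediate
4 | 2-(3-bromofuran-2-yl)ethan-1-ol | OCCc1occc1Br | intermediate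
5 | but-3-en-2-yl acetate (racemic) | CC(OC(C)=O)C=C | starting material
6 | 2-(3-bromofuran-2-yl)acetaldehyde | O=CCc1occc1Br | intermediate
7 | (2S,3R)-1-(3-bromofuran-2-yl)-3-methylpent-4-en-2-ol | Brc1ccoc1C[C@H](O)[C@H](C)C=C | intermediate
8 | 3-bromo-2-[(2S,3R)-2-(4-methoxybenzyloxy)-3-methylpent-4-en-1-yl]furan | Brc1ccoc1C[C@H](OCc2ccc(OC)cc2)[C@H](C)C=C | intermediate
9 | (3S,4S)-5-(3-bromofuran-2-yl)-4-(4-methoxybenzyloxy)-3-methylpentan-2-one | Brc1ccoc1C[C@H](OCc2ccc(OC)cc2)[C@H](C)C(C)=O | intermediate
10 | 3-bromo-2-(bromomethyl)prop-1-ene | BrCC(=C)CBr | starting material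
11 | 2-(bromomethyl)-3-methoxyprop-1-ene | COCC(=C)CBr | intermediate
12 | terminal lithium enolate of 9 | Brc1ccoc1C[C@H](OCc2ccc(OC)cc2)[C@H](C)C(=C)O[Li] | intermediate
13 | (6S,7S)-8-(3-bromofuran-2-yl)-1-methoxy-7-(4-methoxybenzyloxy)-6-methyl-2-methylideneoctan-5-one | Brc1ccoc1C[C@H](OCc2ccc(OC)cc2)[C@H](C)C(=O)CCC(=C)COC | intermediate
14 | 2-[(2S,3S)-4-(3-bromofuran-2-yl)-3-(4-methoxybenzyloxy)butan-2-yl]-2-[3-(methoxymethyl)but-3-en-1-yl]-1,3-dioxolane | Brc1ccoc1C[C@H](OCc2ccc(OC)cc2)[C@H](C)C3(CCC(=C)COC)OCCO3 | intermediate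
15 | isopropylzinc bromide | CC(C)[Zn]Br | starting material
16 | 2-[(2S,3S)-3-(4-methoxybenzyloxy)-4-[3-(propan-2-yl)furan-2-yl]butan-2-yl]-2-[3-(methoxymethyl)but-3-en-1-yl]-1,3-dioxolane | CC(C)c1ccoc1C[C@H](OCc2ccc(OC)cc2)[C@H](C)C3(CCC(=C)COC)OCCO3 | intermediate
17 | cis-2,3-dimethyloxirane (meso) | C[C@H]1O[C@H]1C | starting material
18 | 5-lithio derivative of 16 (lithium on the free furan α-carbon) | [Li]c1cc(C(C)C)c(C[C@H](OCc2ccc(OC)cc2)[C@H](C)C3(CCC(=C)COC)OCCO3)o1 | intermediate
19 | 3-[5-{(2S,3S)-2-(4-methoxybenzyloxy)-3-[2-(3-(methoxymethyl)but-3-en-1-yl)-1,3-dioxolan-2-yl]butyl}-4-(propan-2-yl)furan-2-yl]butan-2-ol (the two butanol centres undefined) | CC(O)C(C)c1cc(C(C)C)c(C[C@H](OCc2ccc(OC)cc2)[C@H](C)C3(CCC(=C)COC)OCCO3)o1 | intermediate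
20 | 3-[5-{(2S,3S)-2-(4-methoxybenzyloxy)-3-[2-(3-(methoxymethyl)but-3-en-1-yl)-1,3-dioxolan-2-yl]butyl}-4-(propan-2-yl)furan-2-yl]butan-2-one (α-centre undefined, epimerisable) | CC(=O)C(C)c1cc(C(C)C)c(C[C@H](OCc2ccc(OC)cc2)[C@H](C)C3(CCC(=C)COC)OCCO3)o1 | intermediate
21 | 2,3,7-trioxabicyclo[2.2.1]hept-5-ene endoperoxide of 20 (bridgeheads are the former furan α-carbons) | CC(=O)C(C)C12OOC(C[C@H](OCc3ccc(OC)cc3)[C@H](C)C4(CCC(=C)COC)OCCO4)(O1)C(C(C)C)=C2 | intermediate
22 | Z-enedione: acetyl–CH(CH3)–CO–CH=C(iPr)–CO–CH2–(S)-CH(OPMB)–(S)-CH(CH3)–dioxolane chain (C4-H centre undefined) | CC(=O)C(C)C(=O)/C=C(C(C)C)\C(=O)C[C@H](OCc2ccc(OC)cc2)[C@H](C)C3(CCC(=C)COC)OCCO3 | intermediate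
23 | bromomagnesium aldolate of the ring-C aldol (4R,5S) | CC(=O)[C@@]1(C)C(=O)C=C(C(C)C)[C@]1(O[Mg]Br)C[C@H](OCc2ccc(OC)cc2)[C@H](C)C3(CCC(=C)COC)OCCO3 | intermediate
24 | (4R,5S)-5-acetyl-5-methyl-3-(propan-2-yl)-4-(trimethylsilyloxy)-4-{(2S,3S)-2-(4-methoxybenzyloxy)-3-[2-(3-(methoxymethyl)but-3-en-1-yl)-1,3-dioxolan-2-yl]butyl}cyclopent-2-en-1-one | CC(=O)[C@@]1(C)C(=O)C=C(C(C)C)[C@]1(O[Si](C)(C)C)C[C@H](OCc2ccc(OC)cc2)[C@H](C)C3(CCC(=C)COC)OCCO3 | intermediate
25 | enol silane of 24 (acetyl converted to 1-(trimethylsilyloxy)vinyl) | C=C(O[Si](C)(C)C)[C@@]1(C)C(=O)C=C(C(C)C)[C@]1(O[Si](C)(C)C)C[C@H](OCc2ccc(OC)cc2)[C@H](C)C3(CCC(=C)COC)OCCO3 | intermediate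
26 | cyclic mixed ketal: tetrahydropyran O9–C5–C6–C7–C8–C1 closed, C1 still carrying the 2-(trimethylsilyloxy)ethoxy group (C1 undefined) | C=C(O[Si](C)(C)C)[C@@]1(C)C(=O)C=C(C(C)C)[C@]12C[C@H](OCc3ccc(OC)cc3)[C@H](C)C(CCC(=C)COC)(OCCO[Si](C)(C)C)O2 | intermediate
27 | tricyclic bridged ether: 9-oxabicyclo[3.3.1]nonan-3-one fused at C4–C5 to the 3-isopropylcyclopentenone; C1 3-(methoxymethyl)but-3-enyl, C4 and C8 methyl, C7 OPMB; (1S,4S,5R,7S,8S) in the overview numbering, same spatial arrangement as in 32 | C1C(=O)[C@@]2(C)C(=O)C=C(C(C)C)[C@]23C[C@H](OCc4ccc(OC)cc4)[C@H](C)[C@@]1(CCC(=C)COC)O3 | intermediate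
28 | vicinal diol from 27 (side-chain alkene dihydroxylated, new centre undefined) | C1C(=O)[C@@]2(C)C(=O)C=C(C(C)C)[C@]23C[C@H](OCc4ccc(OC)cc4)[C@H](C)[C@@]1(CCC(O)(CO)COC)O3 | intermediate
29 | tricyclic methoxymethyl ketone (C1 chain CH2CH2COCH2OCH3; ring stereocentres as in 27) | C1C(=O)[C@@]2(C)C(=O)C=C(C(C)C)[C@]23C[C@H](OCc4ccc(OC)cc4)[C@H](C)[C@@]1(CCC(=O)COC)O3 | intermediate
30 | ring-A β-hydroxy ketone (aldol before dehydration; two new centres undefined) | COCC1(O)C2C(=O)[C@@]3(C)C(=O)C=C(C(C)C)[C@]34C[C@H](OCc5ccc(OC)cc5)[C@H](C)[C@@]2(CC1)O4 | intermediate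
31 | 7-O-(4-methoxybenzyl)alterbrassicicene C, (1R,4R,5R,7S,8S) in the overview numbering | COCC1=C2C(=O)[C@@]3(C)C(=O)C=C(C(C)C)[C@]34C[C@H](OCc5ccc(OC)cc5)[C@H](C)[C@@]2(CC1)O4 | intermediate
32 | alterbrassicicene C, (1R,4R,5R,7S,8S) in the overview numbering | COCC1=C2C(=O)[C@@]3(C)C(=O)C=C(C(C)C)[C@]34C[C@H](O)[C@H](C)[C@@]2(CC1)O4 | target

**Step count**

Total steps: 16. Longest linear sequence: 15 steps (steps 1 to 4 and 6 to 16; step 5 is a one-step side branch).

**Steps most likely to fail**

Step 13. What may go wrong: the C1 oxocarbenium ion may lose a proton to a cyclic enol ether (which would scramble C8), or the C2–C1 closure may be slow because the C7 ether has to sit endo. The fallback forms O9–C1 by a classical cyclodehydration at the C7 ketone level, where C7 is planar; it sets out from 24 and comes back at 32. DDQ removes the PMB group of 24 to give the C7 alcohol F1, and Dess–Martin oxidation gives the C7 ketone F2. Aqueous HCl in THF then removes the silyl ether and the ketal, and the freed C5 hydroxyl condenses with the C1/C7 β-diketone to give the dihydropyranone F3. Intramolecular Michael addition of the acetyl enolate to C1 (KN(SiMe3)2, THF, −78 → 0 °C, acetic acid quench at −78 °C) should give the bridged 3,7-diketone F4, with C8 set by protonation on the exposed O9 face. Lemieux–Johnson cleavage gives the triketone F5, DBU-mediated ring-A condensation gives 7-oxo-alterbrassicicene C F6, and NaBH4 at −78 °C should reduce the only non-conjugated ketone from its exo face to the endo C7 alcohol 32.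

Step 12. What may go wrong: poor facial selectivity at C5 if the magnesium chelate is not formed, or reversal of the aldol addition before silylation. The fallback replaces kinetic chelation control by separation and recycling; it sets out from 22 and comes back at 24. The closure is run under simple amine catalysis (Et3N, CH2Cl2, 0 °C) and silylated as before, and the C4/C5 diastereomer of 24, silyl ether F7, is separated by chromatography. F7 is returned to 22 by fluoride-triggered retro-aldol cleavage (Bu4NF, THF, 0 °C) and resubmitted, so the material is funnelled to 24 over several passes.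

Step 9. What may go wrong: competing deprotonation of the allylic methyl ether by n-BuLi, or opening of the dioxolane by BF3. The fallback generates the same organolithium by halogen–lithium exchange instead of C–H deprotonation; it sets out from 16 and comes back at 18. N-Bromosuccinimide (DMF, −40 °C) brominates the free furan α-position to give the 5-bromofuran F8, and t-BuLi (2 equiv, THF, −78 °C) exchanges bromine for lithium within minutes to give 18, which is used as in step 9 with the epoxide added last at −78 °C.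

Further compounds
F1 | step 13 | C7 alcohol from 24 (PMB removed; silyl ether and ketal kept) | CC(=O)[C@@]1(C)C(=O)C=C(C(C)C)[C@]1(O[Si](C)(C)C)C[C@H](O)[C@H](C)C2(CCC(=C)COC)OCCO2
F2 | step 13 | C7 ketone from F1 (C8 undefined) | CC(=O)[C@@]1(C)C(=O)C=C(C(C)C)[C@]1(O[Si](C)(C)C)CC(=O)C(C)C2(CCC(=C)COC)OCCO2
F3 | step 13 | spiro-free dihydropyranone: 2,3-dihydro-4H-pyran-4-one ring O9–C5–C6–C7(=O)–C8(CH3)=C1 fused to ring C at C5 | CC(=O)[C@@]1(C)C(=O)C=C(C(C)C)[C@]12CC(=O)C(C)=C(CCC(=C)COC)O2
F4 | step 13 | bridged 3,7-diketone (27 with a C7 ketone in place of the PMB ether) | C1C(=O)[C@@]2(C)C(=O)C=C(C(C)C)[C@]23CC(=O)[C@H](C)[C@@]1(CCC(=C)COC)O3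
F5 | step 13 | triketone from F4 (C1 chain CH2CH2COCH2OCH3) | C1C(=O)[C@@]2(C)C(=O)C=C(C(C)C)[C@]23CC(=O)[C@H](C)[C@@]1(CCC(=O)COC)O3
F6 | step 13 | 7-oxo-alterbrassicicene C | COCC1=C2C(=O)[C@@]3(C)C(=O)C=C(C(C)C)[C@]34CC(=O)[C@H](C)[C@@]2(CC1)O4
F7 | step 12 | (4S,5R) diastereomer of 24 | CC(=O)[C@]1(C)C(=O)C=C(C(C)C)[C@@]1(O[Si](C)(C)C)C[C@H](OCc2ccc(OC)cc2)[C@H](C)C3(CCC(=C)COC)OCCO3
F8 | step 9 | 5-bromo derivative of 16 (bromine on the free furan α-carbon) | Brc1cc(C(C)C)c(C[C@H](OCc2ccc(OC)cc2)[C@H](C)C3(CCC(=C)COC)OCCO3)o1
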